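The route rests on disconnecting the pyrrolidine and the cyclopentene at the aza-quaternary carbon, the carbon that carries N and the azepanone C=O, is shared by the azepanone, pyrrolidine and cyclopentene rings and sits next to the tetrasubstituted C=C. That carbon is treated as the α-carbon of a ketone-stabilised azomethine ylide and the C=C as the remnant of a 1,1-disubstituted allene. In one operation a secondary 2-substituted azepan-3-one bearing a vinylidene lactone condenses with a chiral-pool lactone aldehyde, and the ylide adds across the distal allene bond, closing both rings, joining the two halves and setting two stereocentres. The precursors are the amino ketone allene lactone 26 and aldehyde 34.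

Key step: step 24

Remark: C-2 of the azepanone is planarised when the ylide forms, so its configuration in 12–26 and 35 (drawn R, as delivered by the Mannich step) does not matter; aldehydes 15 and 34 are prepared immediately before steps 14 and 24.

Step 1
Reactants: 1 ethyl glyoxylate; 2 p-anisidine
Product: 3 ethyl (E)-2-[(4-methoxyphenyl)imino]acetate
Conditions: MgSO4, CH2Cl2, rt (1 freshly distilled from its toluene solution); filter, concentrate
Reagents that add atoms: none
Why: Imine condensation of an electron-rich aniline with an activated aldehyde is fast and is driven to completion by the drying agent.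

Step 2
Reactants: 3 ethyl (E)-2-[(4-methoxyphenyl)imino]acetate; 4 butanal
Product: 5 ethyl (2R,3R)-3-formyl-2-[(4-methoxyphenyl)amino]pentanoate
Conditions: D-proline (20 mol%), 1,4-dioxane, rt, slow addition of 4 (1.5 equiv); short silica plug, used crude
Reagents that add atoms: none
Why: Proline-catalysed enamine Mannich reaction, in which the anti-enamine of butanal attacks the imine face held by the proline carboxylic acid, so that D-proline should set both new centres syn as (2R,3R).

Step 3
Reactants: 5 ethyl (2R,3R)-3-formyl-2-[(4-methoxyphenyl)amino]pentanoate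
Product: 6 ethyl (2R,3R)-3-(dimethoxymethyl)-2-[(4-methoxyphenyl)amino]pentanoate
Conditions: HC(OMe)3, MeOH, p-TsOH·H2O (0.2 equiv), 0 °C → rt; NaHCO3
Reagents that add atoms: trimethyl orthoformate, COC(OC)OC; methanol, CO
Why: Acid-catalysed acetalisation with the orthoformate as water scavenger should outrun epimerisation and β-elimination of the labile β-amino aldehyde and touches no stereocentre.

Step 4
Reactants: 6 ethyl (2R,3R)-3-(dimethoxymethyl)-2-[(4-methoxyphenyl)amino]pentanoate
Product: 7 (2R,3R)-3-(dimethoxymethyl)-N-methoxy-2-[(4-methoxyphenyl)amino]-N-methylpentanamide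
Conditions: MeNH(OMe)·HCl (3 equiv), iPrMgCl (6 equiv), THF, −20 → 0 °C
Reagents that add atoms: N,O-dimethylhydroxylamine hydrochloride, CNOC.Cl
Why: Weinreb amide formation by magnesium amide aminolysis works on hindered esters at low temperature and leaves the acetal untouched.

Step 5
Reactants: 7 (2R,3R)-3-(dimethoxymethyl)-N-methoxy-2-[(4-methoxyphenyl)amino]-N-methylpentanamide; 8 1-bromo-4-chlorobutane
Product: 10 (3R,4R)-9-chloro-3-(dimethoxymethyl)-4-[(4-methoxyphenyl)amino]nonan-5-one, via 4-chlorobutylmagnesium bromide 9 (not isolated)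
Conditions: 8, Mg, THF, rt; then 7 (0.33 equiv relative to 9), THF, −20 → 0 °C; aq. NH4Cl
Reagents that add atoms: none
Why: Magnesium inserts selectively into the C–Br bond of 8, and Grignard addition to the Weinreb amide stops at the chelated tetrahedral intermediate, so only the ketone forms after the first equivalent has removed the N–H proton.

Step 6
Reactants: 10 (3R,4R)-9-chloro-3-(dimethoxymethyl)-4-[(4-methoxyphenyl)amino]nonan-5-one
Product: 12 (2R)-2-[(2R)-1,1-dimethoxybutan-2-yl]-1-(4-methoxyphenyl)azepan-3-one, via iodo ketone 11 (not isolated)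
Conditions: NaI (1.5 equiv), NaHCO3 (3 equiv), MeCN (0.01 M), 80 °C
Reagents that add atoms: none
Why: Finkelstein exchange followed by 7-exo-tet intramolecular N-alkylation, run dilute with a weak base so that the amine and not the ketone enolate is the nucleophile.

Step 7
Reactants: 12 (2R)-2-[(2R)-1,1-dimethoxybutan-2-yl]-1-(4-methoxyphenyl)azepan-3-one
Product: 14 tert-butyl (2R)-2-[(2R)-1,1-dimethoxybutan-2-yl]-3-oxoazepane-1-carboxylate, via free amine 13 (not isolated)
Conditions: (NH4)2Ce(NO3)6 (3 equiv), MeCN/H2O (3:1), 0 °C, 20 min; CH2Cl2 wash of the acidic phase; then NaHCO3 to pH 8, Boc2O, EtOAc, rt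
Reagents that add atoms: di-tert-butyl dicarbonate, CC(C)(C)OC(=O)OC(=O)OC(C)(C)C
Why: Oxidative dearylation by tetravalent cerium gives a quinone iminium that hydrolyses to benzoquinone and the secondary amine, which is trapped as its carbamate in the same flask; short contact at 0 °C should spare the dimethyl acetal.

Step 8
Reactants: 14 tert-butyl (2R)-2-[(2R)-1,1-dimethoxybutan-2-yl]-3-oxoazepane-1-carboxylate
Product: 15 tert-butyl (2R)-3-oxo-2-[(2R)-1-oxobutan-2-yl]azepane-1-carboxylate
Conditions: pyridinium p-toluenesulfonate (0.2 equiv), acetone/H2O (10:1), 45 °C; extract, dry, use at once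
Reagents that add atoms: water, O
Why: Mild acid-catalysed acetal hydrolysis at an acidity the Boc group tolerates; the 1,4-keto aldehyde is used at once to avoid aldol closure and epimerisation of its α-centre.

Step 9
Reactants: 16 methyl (S)-3-hydroxy-2-methylpropanoate
Product: 17 methyl (S)-3-{[tert-butyl(dimethyl)silyl]oxy}-2-methylpropanoate
Conditions: TBSCl, imidazole, CH2Cl2, 0 °C → rt
Reagents that add atoms: tert-butyldimethylsilyl chloride, CC(C)(C)[Si](C)(C)Cl
Why: Standard silylation of an unhindered primary alcohol.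

Step 10
Reactants: 17 methyl (S)-3-{[tert-butyl(dimethyl)silyl]oxy}-2-methylpropanoate
Product: 18 (S)-3-{[tert-butyl(dimethyl)silyl]oxy}-2-methylpropanal
Conditions: iBu2AlH (1.1 equiv), CH2Cl2, −78 °C; aq. potassium sodium tartrate, cold
Reagents that add atoms: none
Why: Partial ester reduction through the tetrahedral aluminium hemiacetal, which is stable at −78 °C; cold neutral work-up should preserve the α-stereocentre.

Step 11
Reactants: 18 (S)-3-{[tert-butyl(dimethyl)silyl]oxy}-2-methylpropanal
Product: 19 (R)-tert-butyl(dimethyl)[(2-methylbut-3-yn-1-yl)oxy]silane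
Conditions: dimethyl (1-diazo-2-oxopropyl)phosphonate, K2CO3, MeOH, 0 °C → rt
Reagents that add atoms: dimethyl (1-diazo-2-oxopropyl)phosphonate, CC(=O)C(=[N+]=[N-])P(=O)(OC)OC
Why: Ohira–Bestmann homologation converts the aldehyde into the terminal alkyne under mild carbonate conditions, which at 0 °C should cause little erosion of the α-stereocentre.

Step 12
Reactants: 19 (R)-tert-butyl(dimethyl)[(2-methylbut-3-yn-1-yl)oxy]silane
Product: 20 (R)-5-{[tert-butyl(dimethyl)silyl]oxy}-4-methylpent-2-yn-1-ol
Conditions: n-BuLi, THF, −78 °C; (CH2O)n, −78 °C → rt; aq. NH4Cl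
Reagents that add atoms: paraformaldehyde (formaldehyde), C=O
Why: Hydroxymethylation of the lithium acetylide with formaldehyde is a standard C1 homologation.

Step 13
Reactants: 20 (R)-5-{[tert-butyl(dimethyl)silyl]oxy}-4-methylpent-2-yn-1-ol
Product: 21 (R)-[(5-bromo-2-methylpent-3-yn-1-yl)oxy](tert-butyl)dimethylsilane
Conditions: CBr4, PPh3, 2,6-lutidine, CH2Cl2, 0 °C
Reagents that add atoms: carbon tetrabromide, BrC(Br)(Br)Br
Why: Appel bromination of a primary propargylic alcohol under buffered, near-neutral conditions that the silyl ether tolerates.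

Step 14
Reactants: 15 tert-butyl (2R)-3-oxo-2-[(2R)-1-oxobutan-2-yl]azepane-1-carboxylate; 21 (R)-[(5-bromo-2-methylpent-3-yn-1-yl)oxy](tert-butyl)dimethylsilane
Product: 22 tert-butyl (2R)-2-[(3R,4S,6R)-7-{[tert-butyl(dimethyl)silyl]oxy}-4-hydroxy-6-methyl-5-vinylideneheptan-3-yl]-3-oxoazepane-1-carboxylate
Conditions: indium powder (In, 1.5 equiv), 21 (1.3 equiv), THF/H2O (4:1), rt
Reagents that add atoms: none
Why: Indium-mediated Barbier reaction, in which the γ-substituted propargyl indium species should transfer by SE2′ to give the allenyl carbinol, attack the aldehyde and not the ring ketone, and add anti to the azepanone carbon (Felkin–Anh, ethyl as medium group) to set the carbinol centre as (S), syn to ethyl.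

Step 15
Reactants: 22 allenyl carbinol silyl ether
Product: 23 tert-butyl (2R)-2-[(3R,4S,6R)-4,7-dihydroxy-6-methyl-5-vinylideneheptan-3-yl]-3-oxoazepane-1-carboxylate
Conditions: Bu4NF (1.2 equiv), AcOH (1.2 equiv), THF, 0 °C → rt
Reagents that add atoms: none
Why: Fluoride cleavage of the primary silyl ether, buffered with acetic acid so that the α-amino ketone and the allene see no free base.

Step 16
Reactants: 23 allenyl 1,4-diol
Product: 25 tert-butyl (2R)-2-{(1R)-1-[(2S,4R)-4-methyl-5-oxo-3-vinylideneoxolan-2-yl]propyl}-3-oxoazepane-1-carboxylate, via lactol 24 (not isolated)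
Conditions: TEMPO (0.2 equiv), PhI(OAc)2 (2.4 equiv), CH2Cl2, rt
Reagents that add atoms: none
Why: Oxoammonium oxidation selects the primary alcohol, the aldehyde closes onto the secondary hydroxyl to the five-membered lactol and is oxidised again to the lactone, while any reversible hemiketal between that hydroxyl and the ring ketone drains to 25 and the methyl-bearing centre is not enolised in the weakly acidic medium.

Step 17
Reactants: 25 N-Boc vinylidene lactone
Product: 26 (2R)-2-{(1R)-1-[(2S,4R)-4-methyl-5-oxo-3-vinylideneoxolan-2-yl]propyl}-3-oxoazepan-1-ium trifluoroacetate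
Conditions: TFA/CH2Cl2 (1:4), anisole (5 equiv), 0 °C, 30 min; evaporate cold, toluene azeotrope, use directly
Reagents that add atoms: trifluoroacetic acid, OC(=O)C(F)(F)F
Why: Acidolysis of the tert-butyl carbamate at 0 °C with a cation scavenger; the amine is kept protonated so that it cannot isomerise the vinylidene lactone.

Step 18
Reactants: 27 (S)-5-(hydroxymethyl)dihydrofuran-2(3H)-one
Product: 28 (S)-5-[(trityloxy)methyl]dihydrofuran-2(3H)-one
Conditions: TrCl, pyridine, DMAP (cat.), CH2Cl2, rt
Reagents that add atoms: trityl chloride, ClC(c1ccccc1)(c1ccccc1)c1ccccc1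
Why: Selective tritylation of the primary alcohol installs the bulky group that later controls the hydrogenation face.

Step 19
Reactants: 28 (S)-5-[(trityloxy)methyl]dihydrofuran-2(3H)-one
Product: 29 (3R,5S)-3-methyl-5-[(trityloxy)methyl]dihydrofuran-2(3H)-one (trans major)
Conditions: LiN(iPr)2 (1.1 equiv, commercial solution), THF, −78 °C; MeI
Reagents that add atoms: iodomethane, CI
Why: Lactone enolate alkylation anti to the C-5 substituent gives mainly the trans isomer, and the C-3 configuration is irrelevant because that carbon becomes planar in step 20.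

Step 20
Reactants: 29 (3R,5S)-3-methyl-5-[(trityloxy)methyl]dihydrofuran-2(3H)-one
Product: 31 (S)-3-methyl-5-[(trityloxy)methyl]furan-2(5H)-one, via selenide 30 (not isolated)
Conditions: LiN(iPr)2 (commercial solution), THF, −78 °C; PhSeBr; then H2O2 (30%), pyridine, CH2Cl2, 0 °C → rt
Reagents that add atoms: none
Why: Enolate selenenylation followed by selenoxide syn-elimination should give the conjugated butenolide, and any exocyclic methylene isomer converges in step 21.

Step 21
Reactants: 31 (S)-3-methyl-5-[(trityloxy)methyl]furan-2(5H)-one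
Product: 32 (3S,5S)-3-methyl-5-[(trityloxy)methyl]dihydrofuran-2(3H)-one (cis)
Conditions: H2 (1 atm), Pd/C (10 wt%), EtOAc, rt
Reagents that add atoms: none
Why: Heterogeneous hydrogenation delivers hydrogen to the butenolide face opposite the bulky trityloxymethyl group, which sets C-3 cis to C-5 as (3S,5S).

Step 22
Reactants: 32 (3S,5S)-3-methyl-5-[(trityloxy)methyl]dihydrofuran-2(3H)-one
Product: 33 (3S,5S)-5-(hydroxymethyl)-3-methyldihydrofuran-2(3H)-one
Conditions: p-TsOH·H2O (cat.), MeOH/CH2Cl2 (1:1), rt
Reagents that add atoms: none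
Why: Acid-catalysed solvolysis of the trityl ether; the five-membered lactone stays closed and its α-centre is not enolised under these conditions.

Step 23
Reactants: 33 (3S,5S)-5-(hydroxymethyl)-3-methyldihydrofuran-2(3H)-one
Product: 34 (2S,4S)-4-methyl-5-oxooxolane-2-carbaldehyde
Conditions: Dess–Martin periodinane (1.2 equiv), NaHCO3, CH2Cl2, 0 °C → rt; filter, use at once
Reagents that add atoms: none
Why: Buffered Dess–Martin oxidation gives the α-oxy aldehyde without base, so the adjacent stereocentre should survive if the aldehyde is used fresh.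

Step 24
Reactants: 26 amino ketone allene lactone trifluoroacetate; 34 (2S,4S)-4-methyl-5-oxooxolane-2-carbaldehyde
Product: 38 target CNP0315436.2, via free amine 35 (not isolated), via iminium ion 36 (not isolated), via azomethine ylide 37 (not isolated)
Conditions: 34 (1.2 equiv), iPr2NEt (1.0 equiv), powdered 4 Å MS, toluene (0.02 M), rt 1 h, then 90 °C
Reagents that add atoms: none
Why: Proposed new method: the amine freed from 26 condenses with 34 to the iminium ion 36 (aldehyde carbon to N), whose proton α to the ring ketone is removed to give the ketone-stabilised azomethine ylide 37; this adds suprafacially across the distal C=CH2 bond of the tethered allene, bonding the azepanone α-carbon to the central allene carbon and the allene CH2 to the former aldehyde carbon and leaving the proximal C=C as the tetrasubstituted alkene. The closest known reactions are intramolecular cycloadditions of azomethine ylides, made by condensing secondary α-amino esters or ketones with aldehydes, onto tethered unactivated alkenes, and intramolecular dipolar cycloadditions at the distal bond of allenes. The cyclopentene closes in the 5-exo mode with respect to the reacting π bond (three-atom tether from the ylide carbon to the central allene carbon) and the pyrrolidine closes as the [3+2] ring, whereas addition at the proximal bond would need a four-membered or a strained bridged ring. The pyrrolidine CH is set by the iminium geometry (pendant lactone anti to the fully substituted ylide carbon, so that it ends cis to the ketone carbon), and the aza-quaternary carbon by the ethyl-bearing centre of the tether, which should direct the allene to the ylide face that leaves ethyl on the convex face of the new azabicyclo[3.3.0]octene (ethyl cis to the ketone carbon, lactone oxygen cis to N); the α-oxy centre of 34 is carried through unchanged. The step needs deprotonation at the ketone α-carbon to outrun enamine formation toward the α-oxy carbon of the aldehyde and base-induced isomerisation of the vinylidene lactone, which the acidity of the α-amino ketone C–H, the buffered ammonium salt medium, the in-plane orientation of the distal π bond toward the ylide and the short rigid lactone tether should secure.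

Compound list
1 | ethyl glyoxylate | CCOC(=O)C=O | starting material
2 | p-anisidine | COc1ccc(N)cc1 | starting material
3 | ethyl (E)-2-[(4-methoxyphenyl)imino]acetate | CCOC(=O)/C=N/c1ccc(OC)cc1 | intermediate
4 | butanal | CCCC=O | starting material
5 | ethyl (2R,3R)-3-formyl-2-[(4-methoxyphenyl)amino]pentanoate | CC[C@H]([C@@H](Nc1ccc(OC)cc1)C(=O)OCC)C=O | intermediate
6 | ethyl (2R,3R)-3-(dimethoxymethyl)-2-[(4-methoxyphenyl)amino]pentanoate | CC[C@H]([C@@H](Nc1ccc(OC)cc1)C(=O)OCC)C(OC)OC | intermediate
7 | (2R,3R)-3-(dimethoxymethyl)-N-methoxy-2-[(4-methoxyphenyl)amino]-N-methylpentanamide | CC[C@H]([C@@H](Nc1ccc(OC)cc1)C(=O)N(C)OC)C(OC)OC | intermediate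
8 | 1-bromo-4-chlorobutane | ClCCCCBr | starting material
9 | 4-chlorobutylmagnesium bromide | ClCCCC[Mg]Br | intermediate
10 | (3R,4R)-9-chloro-3-(dimethoxymethyl)-4-[(4-methoxyphenyl)amino]nonan-5-one | CC[C@H]([C@@H](Nc1ccc(OC)cc1)C(=O)CCCCCl)C(OC)OC | intermediate
11 | (3R,4R)-3-(dimethoxymethyl)-9-iodo-4-[(4-methoxyphenyl)amino]nonan-5-one | CC[C@H]([C@@H](Nc1ccc(OC)cc1)C(=O)CCCCI)C(OC)OC | intermediate
12 | (2R)-2-[(2R)-1,1-dimethoxybutan-2-yl]-1-(4-methoxyphenyl)azepan-3-one | CC[C@H]([C@H]1N(c2ccc(OC)cc2)CCCCC1=O)C(OC)OC | intermediate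
13 | (2R)-2-[(2R)-1,1-dimethoxybutan-2-yl]azepan-3-one | CC[C@H]([C@H]1NCCCCC1=O)C(OC)OC | intermediate
14 | tert-butyl (2R)-2-[(2R)-1,1-dimethoxybutan-2-yl]-3-oxoazepane-1-carboxylate | CC[C@H]([C@H]1N(C(=O)OC(C)(C)C)CCCCC1=O)C(OC)OC | intermediate
15 | tert-butyl (2R)-3-oxo-2-[(2R)-1-oxobutan-2-yl]azepane-1-carboxylate | CC[C@H]([C@H]1N(C(=O)OC(C)(C)C)CCCCC1=O)C=O | intermediate
16 | methyl (S)-3-hydroxy-2-methylpropanoate | C[C@@H](CO)C(=O)OC | starting material
17 | methyl (S)-3-{[tert-butyl(dimethyl)silyl]oxy}-2-methylpropanoate | C[C@@H](CO[Si](C)(C)C(C)(C)C)C(=O)OC | intermediate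
18 | (S)-3-{[tert-butyl(dimethyl)silyl]oxy}-2-methylpropanal | C[C@@H](CO[Si](C)(C)C(C)(C)C)C=O | intermediate
19 | (R)-tert-butyl(dimethyl)[(2-methylbut-3-yn-1-yl)oxy]silane | CC(C)(C)[Si](C)(C)OC[C@H](C)C#C | intermediate
20 | (R)-5-{[tert-butyl(dimethyl)silyl]oxy}-4-methylpent-2-yn-1-ol | CC(C)(C)[Si](C)(C)OC[C@H](C)C#CCO | intermediate
21 | (R)-[(5-bromo-2-methylpent-3-yn-1-yl)oxy](tert-butyl)dimethylsilane | CC(C)(C)[Si](C)(C)OC[C@H](C)C#CCBr | intermediate
22 | tert-butyl (2R)-2-[(3R,4S,6R)-7-{[tert-butyl(dimethyl)silyl]oxy}-4-hydroxy-6-methyl-5-vinylideneheptan-3-yl]-3-oxoazepane-1-carboxylate | CC[C@H]([C@H]1N(C(=O)OC(C)(C)C)CCCCC1=O)[C@H](O)C(=C=C)[C@@H](C)CO[Si](C)(C)C(C)(C)C | intermediate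
23 | tert-butyl (2R)-2-[(3R,4S,6R)-4,7-dihydroxy-6-methyl-5-vinylideneheptan-3-yl]-3-oxoazepane-1-carboxylate | CC[C@H]([C@H]1N(C(=O)OC(C)(C)C)CCCCC1=O)[C@H](O)C(=C=C)[C@@H](C)CO | intermediate
24 | lactol of 25 (5-hydroxy-4-methyl-3-vinylideneoxolan-2-yl, anomers) | CC[C@H]([C@H]1N(C(=O)OC(C)(C)C)CCCCC1=O)[C@@H]2OC(O)[C@H](C)C2=C=C | intermediate
25 | tert-butyl (2R)-2-{(1R)-1-[(2S,4R)-4-methyl-5-oxo-3-vinylideneoxolan-2-yl]propyl}-3-oxoazepane-1-carboxylate | CC[C@H]([C@H]1N(C(=O)OC(C)(C)C)CCCCC1=O)[C@@H]2OC(=O)[C@H](C)C2=C=C | intermediate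
26 | (2R)-2-{(1R)-1-[(2S,4R)-4-methyl-5-oxo-3-vinylideneoxolan-2-yl]propyl}-3-oxoazepan-1-ium trifluoroacetate | CC[C@H]([C@H]1[NH2+]CCCCC1=O)[C@@H]2OC(=O)[C@H](C)C2=C=C.[O-]C(=O)C(F)(F)F | intermediate
27 | (S)-5-(hydroxymethyl)dihydrofuran-2(3H)-one | OC[C@@H]1CCC(=O)O1 | starting material
28 | (S)-5-[(trityloxy)methyl]dihydrofuran-2(3H)-one | C(OC[C@@H]1CCC(=O)O1)(c2ccccc2)(c2ccccc2)c2ccccc2 | intermediate
29 | (3R,5S)-3-methyl-5-[(trityloxy)methyl]dihydrofuran-2(3H)-one (trans) | C(OC[C@@H]1C[C@@H](C)C(=O)O1)(c2ccccc2)(c2ccccc2)c2ccccc2 | intermediate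
30 | (5S)-3-methyl-3-(phenylselanyl)-5-[(trityloxy)methyl]dihydrofuran-2(3H)-one (SePh anti to the trityloxymethyl group) | C(OC[C@@H]1C[C@]([Se]c2ccccc2)(C)C(=O)O1)(c3ccccc3)(c3ccccc3)c3ccccc3 | intermediate
31 | (S)-3-methyl-5-[(trityloxy)methyl]furan-2(5H)-one | C(OC[C@@H]1C=C(C)C(=O)O1)(c2ccccc2)(c2ccccc2)c2ccccc2 | intermediate
32 | (3S,5S)-3-methyl-5-[(trityloxy)methyl]dihydrofuran-2(3H)-one (cis) | C(OC[C@@H]1C[C@H](C)C(=O)O1)(c2ccccc2)(c2ccccc2)c2ccccc2 | intermediate
33 | (3S,5S)-5-(hydroxymethyl)-3-methyldihydrofuran-2(3H)-one | OC[C@@H]1C[C@H](C)C(=O)O1 | intermediate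
34 | (2S,4S)-4-methyl-5-oxooxolane-2-carbaldehyde | O=C[C@@H]1C[C@H](C)C(=O)O1 | intermediate
35 | free amine of 26 (secondary amino ketone with allene lactone) | CC[C@H]([C@H]1NCCCCC1=O)[C@@H]2OC(=O)[C@H](C)C2=C=C | intermediate
36 | iminium ion from 35 and 34 (trifluoroacetate, pendant lactone anti to the ring α-carbon) | CC[C@H]([C@H]1/[N+](=C/[C@@H]3C[C@H](C)C(=O)O3)CCCCC1=O)[C@@H]2OC(=O)[C@H](C)C2=C=C.[O-]C(=O)C(F)(F)F | intermediate
37 | ketone-stabilised azomethine ylide | CC[C@H]([C-]1/[N+](=C/[C@@H]3C[C@H](C)C(=O)O3)CCCCC1=O)[C@@H]2OC(=O)[C@H](C)C2=C=C | intermediate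
38 | CNP0315436.2 | CC[C@H]1[C@@H]2OC(=O)[C@H](C)C2=C2C[C@@H]([C@@H]3C[C@H](C)C(=O)O3)N3CCCCC(=O)[C@]213 | target

Total step count: 24. Longest linear sequence: 13 steps (steps 1–8, 14–17 and 24).

Steps most likely to fail

1. Step 24. The ylide may not add to the unactivated allene, may add to the wrong face at the aza-quaternary carbon, or the vinylidene lactone may isomerise before it cyclises. Fallback with established reactions only, closing the two rings one after the other; it sets out from 20 (with 15 and 34) and comes back at 38. Trans-hydroalumination of 20 with NaAlH2(OCH2CH2OMe)2 and quenching with NBS gives the (Z)-2-bromo allylic alcohol F1, and CBr4/PPh3 gives the allylic bromide F2. Indium-mediated 2-bromoallylation of 15 with F2 gives the branched bromovinyl carbinol F3 (both epimers at the new CH are usable, since that carbon becomes sp2 later). Intramolecular Pd-catalysed α-alkenylation of the ring ketone (Pd(PPh3)4, KOPh, THF, 70 °C) closes the cyclopentane at the aza-quaternary carbon and gives the spirocyclic methylenecyclopentane F4. A Me2AlCl-promoted carbonyl-ene reaction of F4 with 34 forms the bond to the former aldehyde carbon and moves the double bond into the tetrasubstituted position, giving the homoallylic alcohol F5. Bu4NF/AcOH gives the triol F6; TEMPO/PhI(OAc)2 lactonises the primary alcohol onto the ring hydroxyl and, on prolonged reaction, oxidises the remaining carbinol, giving the keto lactone F7. TFA removes the Boc group to give the amino ketone F8 (as trifluoroacetate), and intramolecular reductive amination (NaBH(OAc)3, AcOH, CH2Cl2) closes the pyrrolidine to 38, hydride arriving on the less hindered face.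

2. Step 14. Transfer from indium may go partly by the SE2 path to the homopropargylic alcohol, or the Felkin–Anh preference may be eroded in the aqueous medium. Fallback with a preformed reagent that can only react through a closed six-membered SE2′ transition state; it sets out from 19 (with 15) and comes back at 22. Lithiation of 19 (n-BuLi, THF, −78 °C) and homologation with ICH2B(pin) gives the propargyl pinacol boronate F9, which is stirred with 15 in toluene at 0 °C → rt; aqueous work-up releases 22.

3. Step 6. Seven-membered N-alkylation by the hindered, weakly nucleophilic N-aryl amine may be slow, so that enolate C- or O-alkylation and oligomerisation compete. Fallback that changes the nucleophile to a sulfonamide anion; it sets out from 10 and comes back at 13, which is converted into 14 by the carbamate formation of step 7. (NH4)2Ce(NO3)6 in MeCN/H2O at 0 °C removes the aryl group to give the primary amino chloro ketone F10 (kept as its salt), 2-nitrobenzenesulfonyl chloride with NaHCO3 gives the sulfonamide F11, Cs2CO3 with catalytic NaI in DMF at 50 °C closes the ring to the N-sulfonyl azepanone F12, and PhSH/K2CO3 in MeCN removes the sulfonyl group to give 13.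

Further compounds
F1 | step 24 | (R,Z)-2-bromo-5-{[tert-butyl(dimethyl)silyl]oxy}-4-methylpent-2-en-1-ol | CC(C)(C)[Si](C)(C)OC[C@H](C)/C=C(\Br)CO
F2 | step 24 | (R,Z)-[(4,5-dibromo-2-methylpent-3-en-1-yl)oxy](tert-butyl)dimethylsilane | CC(C)(C)[Si](C)(C)OC[C@H](C)/C=C(\Br)CBr
F3 | step 24 | bromovinyl carbinol from 15 and F2 (epimers at the CH bearing the bromovinyl group) | CC[C@H]([C@H]1N(C(=O)OC(C)(C)C)CCCCC1=O)[C@H](O)C(C(Br)=C)[C@@H](C)CO[Si](C)(C)C(C)(C)C
F4 | step 24 | N-Boc spirocyclic methylenecyclopentane (azepanone spiro-fused at the aza-quaternary carbon) | CC[C@H]1[C@H](O)C([C@@H](C)CO[Si](C)(C)C(C)(C)C)C(=C)[C@]12N(C(=O)OC(C)(C)C)CCCCC2=O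
F5 | step 24 | carbonyl-ene adduct of F4 and 34 (homoallylic alcohol, carbinol epimers) | CC[C@H]1[C@H](O)C([C@@H](C)CO[Si](C)(C)C(C)(C)C)=C(CC(O)[C@@H]3C[C@H](C)C(=O)O3)[C@]12N(C(=O)OC(C)(C)C)CCCCC2=O
F6 | step 24 | triol from F5 | CC[C@H]1[C@H](O)C([C@@H](C)CO)=C(CC(O)[C@@H]3C[C@H](C)C(=O)O3)[C@]12N(C(=O)OC(C)(C)C)CCCCC2=O
F7 | step 24 | N-Boc keto lactone (cyclopentene-fused methyl lactone with 2-oxoethyl side chain carrying the pendant lactone) | CC[C@H]1[C@@H]2OC(=O)[C@H](C)C2=C(CC(=O)[C@@H]3C[C@H](C)C(=O)O3)[C@]14N(C(=O)OC(C)(C)C)CCCCC4=O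
F8 | step 24 | amino ketone from F7 (handled as trifluoroacetate) | CC[C@H]1[C@@H]2OC(=O)[C@H](C)C2=C(CC(=O)[C@@H]3C[C@H](C)C(=O)O3)[C@]14NCCCCC4=O
F9 | step 14 | (R)-tert-butyl(dimethyl){[2-methyl-5-(4,4,5,5-tetramethyl-1,3,2-dioxaborolan-2-yl)pent-3-yn-1-yl]oxy}silane | CC(C)(C)[Si](C)(C)OC[C@H](C)C#CCB1OC(C)(C)C(C)(C)O1
F10 | step 6 | (3R,4R)-4-amino-9-chloro-3-(dimethoxymethyl)nonan-5-one | CC[C@H]([C@@H](N)C(=O)CCCCCl)C(OC)OC
F11 | step 6 | N-[(3R,4R)-9-chloro-3-(dimethoxymethyl)-5-oxononan-4-yl]-2-nitrobenzenesulfonamide | CC[C@H]([C@@H](NS(=O)(=O)c1ccccc1[N+](=O)[O-])C(=O)CCCCCl)C(OC)OC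
F12 | step 6 | (2R)-2-[(2R)-1,1-dimethoxybutan-2-yl]-1-(2-nitrobenzenesulfonyl)azepan-3-one | CC[C@H]([C@H]1N(S(=O)(=O)c2ccccc2[N+](=O)[O-])CCCCC1=O)C(OC)OC
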